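The constants are those of an exercise; the run is a simulation.

We set how fast free G is caught by D against how fast G.D is given back, each per catalyst, in this one flask.

    X + G ⇌ G + D (K1 = 6.2, k1 = 0.092 /M/s)
    G + D ⇌ G.D (K2 = 9.0 /M, k2 = 0.11 /M/s)
    L + G.D → G + Z (k3 = 0.12 /M/s)
    L → Q (k4 = 1.9 × 10⁻⁵ /s)
X 0.50 M; L 0.700 equiv; G 0.068 mol%
1. the form that holds most of the catalyst when 10% of the X are converted (G / G.D)
2. its share of the catalyst then
3. apparent order in G when 10% of the X are converted (percent change of the rate of making Z for one percent more G charged)
4. apparent order in L when 10% of the X are converted (percent change of the rate of making Z for one percent more L charged)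

By our own reckoning the first step turns over the tenth of X in about 0.936 h, and by then the loss to Q leaves L at 93.8% of its charge. We count that whole tenth as D and leave out the part that has already gone on to Z. Then:

capture per G, with D at 10% of the X charged: 0.00550 /s

release per G.D, backward plus on to Z: 0.0122 /s + 0.0394 /s = 0.0516 /s

hold ratio, G.D over G: 0.107

A G.D lives 19.4 s, far shorter than 0.936 h, so it keeps pace with D and L and time drops out. This hold ratio, capture per G over release per G.D, makes G the resting state, with 90.4% of the catalyst. The ratio contains no G, so we expect order 1 in G. L sits in the release, so:

order in L: 0.310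

The forecast says G at 90.7%, with orders 1.02 in G and 0.3 in L, since “G.D's breakdown is mostly L-driven, so added L largely cancels itself”.

The flask gives G at 90.8%, with orders 1.0 in G and 0.30 in L. With twice the G, the tenth came in 0.499 of the time and the rate stood 2.01 times as high, while the hold ratio for that shorter loss of L is 0.104, close to this flask's. In this flask at 20.0 h, with D at 44.4% of the X charged and L at 7.74% of its charge, the hold ratio is 1.58, which puts 61.2% of the catalyst in G.D, and the flask held 61.2% there.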